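Teal takes out 90% of the target at 20 h, and I first asked which number its outcome hung on.

common to all: coupling partner 0.177 M
- zeta: starting material 0.071 M; second substrate 0.071 M; temperature 110 °C; the very flask that is asked about, followed so far
- delta: starting material 0.11 M; second substrate 0.071 M; temperature 116 °C; run made earlier
- flask: starting material 0.071 M; second substrate 0.0710 M; temperature 110 °C; time 20 h

- zeta (time / h: target / %): 4.00: 16.4; 8.00: 16.7; 12.0: 15.8; 15.0: 16.5; 20.0: 17.0
- delta (time / min: target / %): 5.00: 26.9; 15.0: 25.6; 30.0: 18.2; 40.0: 16.4; 60.0: 15.2

(scatter of a reading: 1 percentage point)

- green: change nothing and wait 10 h more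
- amber: at 20 h add coupling partner, 100% of the amount charged, then wait 10 h
- violet: at 20 h raise the temperature by 15 K, then wait 10 h
- teal: at 20 h take out 90% of the target then present, then wait 10 h

- removed target is counted in
- additions bring no volume worth counting

* target, in percent of the starting material first charged, at 20 h
* what to do for the largest gain in target; "none" if nothing gains more than 2 percentage points (green / amber / violet / teal / none)
* target present, with what was taken out counted in, in percent of the starting material first charged, after violet
* target present, with what was taken out counted in, in percent of the starting material first charged, after teal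

I began by counting turnovers. In the delta run the target fell from its early readings towards a plateau, and the excess over the last reading, taken between 15.0 min and 30.0 min, gave a half-life of about 8.36 min. That number need not be good. The further 10 h holds 71.7 such half-lives, and with the half-life off by a factor 10, for the cooler zeta flask say, 7.17 remain, leaving 0.694% of a disturbance. The charge mattered little too: delta started from 0.11 M and its last reading, 15.2%, lay near the zeta readings.

The level matters. I took the plateau share f as the fraction of the material in the balance that stands as target after relaxing, the mark of thermodynamic control. Counting the whole charge as in the balance, teal's total is the part removed, the removed fraction times f, plus f times what stays. A shift in f moves that total 1.60 times as far, so f had to be known well. The mean of the zeta readings gave f = 16.5%, and my teal total was 28.9%.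

The forecast gave 16.5% (15.7% to 17.3%) for now, chose teal, and put violet at 14% and teal at 28.5%, a little under my total: “Removing target lets the pool refill”.

The zeta flask gave 15.9% at 20 h. Teal gained 12 percentage points, reaching 27.8%, and violet reached 14.5%.

    starting material + coupling partner → target (k = 0.00788 M⁻¹ s⁻¹, Ea = 62.0 kJ mol⁻¹)
    second substrate + coupling partner → second product (k = 0.00250 M⁻¹ s⁻¹, Ea = 87.0 kJ mol⁻¹)
    starting material + second substrate → cross product (k = 0.00107 M⁻¹ s⁻¹, Ea = 92.0 kJ mol⁻¹)
    target ⇌ isomer of the product (K = 4.96, k = 0.00126 s⁻¹, Ea = 100 kJ mol⁻¹, ΔH = 9.00 kJ mol⁻¹)
    coupling partner → decomposition product (k = 1.07 × 10⁻⁶ s⁻¹, Ea = 129 kJ mol⁻¹)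
    (constants at 110 °C)

My f was read over the whole charge, and cross product held 5.34% in the zeta flask, so over the rest of the charge f comes to 17.4%. The neighbouring flask was charged with 0.071 M of coupling partner, the limiting reagent at 1.00 equiv. At 20.0 h it had 2.1% of its starting material left and 31.0% as cross product, so 66.9% stood in the balance. Times 17.4% that is 11.6%, and the neighbouring flask held 11.2% of target.

(All runs are calculated on assumed constants; the scatter is artificial.)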